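**Retrosynthetic overview**
1. Side chain C2′–C3′: alkene cross-metathesis then hydrogenation joins (S)-3-allyl-5,7-dimethoxyphthalide to tridec-12-ene-2,5-dione.
2. The ene-1,4-dione comes from non-8-enal and methyl vinyl ketone (Stetter).
3. The C3–allyl bond, the C3 stereocentre and the lactone ring (the only ring formed) arise together from 2-formyl-4,6-dimethoxybenzoic acid and allylSiMe3 under a chiral silylium–IDPi ion pair (new reaction).
4. The formyl acid comes from 2-bromo-3,5-dimethoxybenzaldehyde by Pd hydroxycarbonylation; the benzene ring is bought.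

Assumption: non-8-enal and 2-bromo-3,5-dimethoxybenzaldehyde are taken as catalogue chemicals, and the IDPi antipode meant in step 3 is the one that delivers allyl to the Si face of the formyl group (to be fixed in the first run; both antipodes are equally accessible).

**Step 1**
Reactants: 1 non-8-enal; 2 but-3-en-2-one (methyl vinyl ketone)
Product: 3 tridec-12-ene-2,5-dione
Conditions: 3-benzyl-5-(2-hydroxyethyl)-4-methylthiazolium chloride (10 mol%), Et3N (0.5 equiv), 2 (1.3 equiv), EtOH, 80 °C
Reagents that add atoms: none
Why: Stetter reaction, in which the thiazolylidene turns the aldehyde into a Breslow acyl-anion equivalent that adds 1,4 to the enone and gives the 1,4-diketone directly, the remote terminal alkene being inert.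

**Step 2**
Reactants: 4 2-bromo-3,5-dimethoxybenzaldehyde
Product: 5 2-formyl-4,6-dimethoxybenzoic acid
Conditions: Pd(OAc)2 (3 mol%), Xantphos (4 mol%), CO (1 atm), H2O (10 equiv), Et3N (3 equiv), 1,4-dioxane, 90 °C; then 1 M HCl
Reagents that add atoms: carbon monoxide, [C-]#[O+]; water, O
Why: Pd-catalysed hydroxycarbonylation (oxidative addition into C–Br, CO insertion, hydrolysis of the acyl-palladium) leaves the aldehyde untouched and gives the acid, which rests as a ring–chain tautomeric pseudo-acid (3-hydroxy-5,7-dimethoxyphthalide) without any fixed stereocentre.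

**Step 3**
Reactants: 5 2-formyl-4,6-dimethoxybenzoic acid; 6 allyltrimethylsilane
Product: 9 (3S)-5,7-dimethoxy-3-(prop-2-en-1-yl)-2-benzofuran-1(3H)-one, via silyl ester aldehyde 7 (not isolated), via bis-silyl homoallyl ether 8 (not isolated)
Conditions: confined BINOL-derived IDPi (N-triflyl core, 1 mol%), 6 (3.2 equiv), toluene/CH2Cl2, 5 added slowly at −78 °C, then −50 °C; then 1 M HCl, THF, rt
Reagents that add atoms: none
Why: Proposed new method: allylSiMe3 silylates the IDPi acid to a chiral silylium–imidodiphosphorimidate ion pair and, with loss of propene, tracelessly silylates the carboxyl group so that the pseudo-acid is drawn into its open formyl form 7; the silylium ion then activates the aldehyde as a silyloxocarbenium ion inside the confined chiral anion, allyl is delivered to its Si face (Hosomi–Sakurai, sets C3 as S) to give 8, and acidic work-up desilylates and lactonises at the acyl carbon without touching the new C–O stereocentre; the closest known reaction type is the IDPi/silylium-catalysed asymmetric Hosomi–Sakurai allylation of simple aldehydes, not yet shown on free o-formylbenzoic acids (phthalide pseudo-acids) or as a phthalide-forming cascade.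

**Step 4**
Reactants: 9 (3S)-5,7-dimethoxy-3-(prop-2-en-1-yl)-2-benzofuran-1(3H)-one; 3 tridec-12-ene-2,5-dione
Product: 11 (3S)-3-(10,13-dioxotetradecyl)-5,7-dimethoxy-2-benzofuran-1(3H)-one (CJ-13,015), via cross-metathesis alkene 10 (not isolated)
Conditions: 3 (2.5 equiv), Hoveyda–Grubbs II (4 mol%), CH2Cl2, 40 °C; then solvent swap to EtOAc, 10% Pd/C, H2 (1 atm), rt
Reagents that add atoms: none
Why: Olefin cross-metathesis of two terminal type-I alkenes (ethene lost, excess 3 favours the cross product) followed by heterogeneous hydrogenation of the E/Z alkene, neither of which touches C3, the ketones or the lactone at 1 atm H2.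

**Compound list**
1 | non-8-enal | C=CCCCCCCC=O | starting material
2 | but-3-en-2-one (methyl vinyl ketone) | CC(=O)C=C | starting material
3 | tridec-12-ene-2,5-dione | CC(=O)CCC(=O)CCCCCCC=C | intermediate
4 | 2-bromo-3,5-dimethoxybenzaldehyde | COc1cc(OC)c(Br)c(C=O)c1 | starting material
5 | 2-formyl-4,6-dimethoxybenzoic acid (open form drawn; rests as ring tautomer 3-hydroxy-5,7-dimethoxyphthalide, no fixed stereocentre) | COc1cc(OC)c(C(=O)O)c(C=O)c1 | intermediate
6 | allyltrimethylsilane (trimethyl(prop-2-en-1-yl)silane) | C=CC[Si](C)(C)C | starting material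
7 | trimethylsilyl 2-formyl-4,6-dimethoxybenzoate | COc1cc(OC)c(C(=O)O[Si](C)(C)C)c(C=O)c1 | intermediate
8 | trimethylsilyl 2,4-dimethoxy-6-[(1S)-1-(trimethylsilyloxy)but-3-en-1-yl]benzoate | COc1cc(OC)c(C(=O)O[Si](C)(C)C)c(c1)[C@H](CC=C)O[Si](C)(C)C | intermediate
9 | (3S)-5,7-dimethoxy-3-(prop-2-en-1-yl)-2-benzofuran-1(3H)-one ((S)-3-allyl-5,7-dimethoxyphthalide) | COc1cc(OC)c2c(c1)[C@H](CC=C)OC2=O | intermediate
10 | (3S)-5,7-dimethoxy-3-[(2E)-10,13-dioxotetradec-2-en-1-yl]-2-benzofuran-1(3H)-one (E major, Z also formed) | COc1cc(OC)c2c(c1)[C@H](C/C=C/CCCCCCC(=O)CCC(C)=O)OC2=O | intermediate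
11 | (3S)-3-(10,13-dioxotetradecyl)-5,7-dimethoxy-2-benzofuran-1(3H)-one (CJ-13,015) | COc1cc(OC)c2c(c1)[C@H](CCCCCCCCCC(=O)CCC(C)=O)OC2=O | target

**Step count and risks**
Total step count: 4. Longest linear sequence: 3 (4 → 5 → 9 → 11); step 1 runs in parallel.

The three steps most likely to fail, with fallbacks:

Step 3, the new reaction. The electron-rich silyl ester carbonyl next to the formyl group may hold the silylium ion and slow turnover. A competing path through the cyclic O-silyl lactol (phthalidyl cation) may have a different facial bias and lower the ee. The fallback uses known chemistry, sets out from 4 and comes back at 9, so it also replaces step 2. Chiral phosphoric acid-catalysed allylboration of 4 with allylboronic acid pinacol ester and (S)-TRIP (5 mol%, toluene, −30 °C) gives first the boronate 2-{[(1S)-1-(2-bromo-3,5-dimethoxyphenyl)but-3-en-1-yl]oxy}-4,4,5,5-tetramethyl-1,3,2-dioxaborolane F1 and, after aqueous work-up, (1S)-1-(2-bromo-3,5-dimethoxyphenyl)but-3-en-1-ol F2. The (R)-acid is known to give the (R)-carbinols of aryl aldehydes, hence (S)-TRIP here. Pd-catalysed intramolecular alkoxycarbonylation of F2 (Pd(OAc)2/Xantphos, CO 1 atm, Et3N, toluene, 90 °C) then closes the lactone to 9 with the C–O stereocentre untouched.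

Step 4. The 1,4-dione partner may chelate the ruthenium carbene. Its hydrogenated excess and homodimer must be separated from the product. Ru-hydride alkene migration would give chain-shortened homologues. The fallback sets out from 9 (with 1 and 2) and comes back at 11, building the diketone last. Cross-metathesis of 9 with an excess of non-8-enal 1 gives (8E)-10-[(1S)-4,6-dimethoxy-3-oxo-1,3-dihydro-2-benzofuran-1-yl]dec-8-enal F3. Hydrogenation (Pd/C, H2 1 atm, EtOAc) gives 10-[(1S)-4,6-dimethoxy-3-oxo-1,3-dihydro-2-benzofuran-1-yl]decanal F4. A thiazolium-catalysed Stetter reaction of F4 with methyl vinyl ketone 2 (conditions of step 1) gives 11; the weakly basic conditions do not epimerise C3.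

Step 2. The C–Br bond is flanked by formyl and methoxy groups on an electron-rich ring, so oxidative addition and hydrolysis of the hindered acyl-palladium may be slow, and protodebromination may compete. The fallback sets out from 4 and comes back at 5 without palladium. Acetalisation of 4 (ethylene glycol, TsOH cat., toluene, Dean–Stark) gives 2-(2-bromo-3,5-dimethoxyphenyl)-1,3-dioxolane F5. Bromine–lithium exchange (n-BuLi, THF, −78 °C) gives [2-(1,3-dioxolan-2-yl)-4,6-dimethoxyphenyl]lithium F6. Quenching with CO2 gives, on acidification, 2-(1,3-dioxolan-2-yl)-4,6-dimethoxybenzoic acid F7. Stirring F7 with 2 M HCl in THF removes the acetal and gives 5.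

**Further compounds**
F1 | step 3 | 2-{[(1S)-1-(2-bromo-3,5-dimethoxyphenyl)but-3-en-1-yl]oxy}-4,4,5,5-tetramethyl-1,3,2-dioxaborolane | COc1cc(OC)c(Br)c(c1)[C@H](CC=C)OB1OC(C)(C)C(C)(C)O1
F2 | step 3 | (1S)-1-(2-bromo-3,5-dimethoxyphenyl)but-3-en-1-ol | COc1cc(OC)c(Br)c(c1)[C@H](CC=C)O
F3 | step 4 | (8E)-10-[(1S)-4,6-dimethoxy-3-oxo-1,3-dihydro-2-benzofuran-1-yl]dec-8-enal | COc1cc(OC)c2c(c1)[C@H](C/C=C/CCCCCCC=O)OC2=O
F4 | step 4 | 10-[(1S)-4,6-dimethoxy-3-oxo-1,3-dihydro-2-benzofuran-1-yl]decanal | COc1cc(OC)c2c(c1)[C@H](CCCCCCCCCC=O)OC2=O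
F5 | step 2 | 2-(2-bromo-3,5-dimethoxyphenyl)-1,3-dioxolane | COc1cc(OC)c(Br)c(c1)C1OCCO1
F6 | step 2 | [2-(1,3-dioxolan-2-yl)-4,6-dimethoxyphenyl]lithium | COc1cc(OC)c([Li])c(c1)C1OCCO1
F7 | step 2 | 2-(1,3-dioxolan-2-yl)-4,6-dimethoxybenzoic acid | COc1cc(OC)c(C(=O)O)c(c1)C1OCCO1
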